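**Strategy.** With the heptane chain numbered C1 (on ring A, the 3,4-dihydroxy-5-methoxyphenyl ring) to C7 (on ring B), the target is an all-cis tetrahydropyran whose ring is O, C1–C5. Everything rests on opening it at C1=C2 of the corresponding glycal: the C1–O bond with ring A is carried as a ring A benzoate on the C5 oxygen, C2 as the inner carbon of a vinyl group on C3. One titanium-alkylidene carbonyl–olefin metathesis joins the ester carbon C1 to C2 and closes the six-membered aryl enol ether. Its precursor is an anti-1,3-diol derivative (C5 benzoate, C3 silyl ether) that one Evans–Tishchenko reduction assembles; hydrogenation then sets C1.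

Key step: step 9

Remark: in chain numbering the target is C1 S, C3 R, C5 S (all three pyran substituents cis, i.e. 2S,4R,6S in pyran numbering), which corresponds to the anti (3R,5S) open-chain precursor 13; the C5 centre is taken from a ketone hydrogenation of known facial sense so that the only stereocentre under reagent control is set reliably.

Step 1
Reactants: 1 4-(benzyloxy)-3-methoxybenzyl alcohol
Product: 2 4-(benzyloxy)-3-methoxybenzyl chloride
Conditions: SOCl2, CH2Cl2, 0 °C → rt
Reagents that add atoms: thionyl chloride, ClS(Cl)=O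
Why: Chlorination of an electron-rich benzylic alcohol with thionyl chloride (collapse of the chlorosulfite) is fast at 0 °C and should leave the aryl benzyl ether untouched.

Step 2
Reactants: 2 4-(benzyloxy)-3-methoxybenzyl chloride; 3 methyl acetoacetate
Product: 5 methyl 5-[4-(benzyloxy)-3-methoxyphenyl]-3-oxopentanoate, via acetoacetate dianion 4 (not isolated)
Conditions: NaH, THF, 0 °C; n-BuLi, 0 °C; then 2, 0 °C → rt; aq. NH4Cl
Reagents that add atoms: none
Why: Weiler dianion alkylation, in which the doubly deprotonated acetoacetate reacts only at its more basic terminal carbon with the reactive benzylic chloride and so lays down C3–C7 with ring B attached.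

Step 3
Reactants: 5 methyl 5-[4-(benzyloxy)-3-methoxyphenyl]-3-oxopentanoate
Product: 6 methyl (3S)-5-[4-(benzyloxy)-3-methoxyphenyl]-3-hydroxypentanoate
Conditions: RuCl2[(S)-BINAP] (0.5 mol%), H2 (4 atm), MeOH, 80 °C
Reagents that add atoms: none
Why: Noyori asymmetric hydrogenation of a β-keto ester, in which the ester carbonyl chelates ruthenium and the (S)-BINAP ligand directs hydride to the ketone face that gives the S carbinol (the future C5), the same sense as for simple 3-oxoalkanoates, while ruthenium should not hydrogenolyse the benzyl ether.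

Step 4
Reactants: 6 methyl (3S)-5-[4-(benzyloxy)-3-methoxyphenyl]-3-hydroxypentanoate
Product: 7 (3S)-5-[4-(benzyloxy)-3-methoxyphenyl]-3-hydroxy-N-methoxy-N-methylpentanamide
Conditions: MeNH(OMe)·HCl, i-PrMgCl, THF, −20 → 0 °C
Reagents that add atoms: N,O-dimethylhydroxylamine hydrochloride, CNOC.Cl
Why: Weinreb amide formation by aminolysis of the ester with the chloromagnesium amide, which proceeds at low temperature on unprotected β-hydroxy esters (the alkoxide is carried through) and does not touch the carbinol centre.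

Step 5
Reactants: 7 (3S)-5-[4-(benzyloxy)-3-methoxyphenyl]-3-hydroxy-N-methoxy-N-methylpentanamide
Product: 8 (5S)-7-[4-(benzyloxy)-3-methoxyphenyl]-5-hydroxyhept-1-en-3-one
Conditions: CH2=CHMgBr (3.5 equiv), THF, −78 → 0 °C; inverse quench into cold 1 M HCl; used at once
Reagents that add atoms: vinylmagnesium bromide, C=C[Mg]Br
Why: Weinreb ketone synthesis, in which the chelated adduct releases the ketone only on the acidic inverse quench, so that a single vinyl group (C2 and the carbon later expelled) is delivered and the liberated amine is protonated before it can add to the enone.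

Step 6
Reactants: 9 3,4-dihydroxy-5-methoxybenzaldehyde
Product: 10 3,4-bis(benzyloxy)-5-methoxybenzaldehyde
Conditions: BnBr, K2CO3, DMF, 60 °C
Reagents that add atoms: benzyl bromide, BrCc1ccccc1
Why: Williamson ether synthesis on both phenols, with benzyl chosen because it should survive samarium, silyl triflate and titanium alkylidene chemistry and leaves in the final hydrogenation.

Step 7
Reactants: 8 (5S)-7-[4-(benzyloxy)-3-methoxyphenyl]-5-hydroxyhept-1-en-3-one; 10 3,4-bis(benzyloxy)-5-methoxybenzaldehyde
Product: 12 (3R,5S)-7-[4-(benzyloxy)-3-methoxyphenyl]-3-hydroxyhept-1-en-5-yl 3,4-bis(benzyloxy)-5-methoxybenzoate, via samarium-bound hemiacetal 11 (not isolated)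
Conditions: 10 (3 equiv), SmI2 (0.3 equiv, premixed with 10), THF, −10 °C, dark
Reagents that add atoms: none
Why: Evans–Tishchenko reduction, in which the C5 hydroxyl adds to the aldehyde on trivalent samarium and the hemiacetal hydrogen is passed intramolecularly to the C3 ketone through a chair-like six-membered transition state with equatorial substituents, which should set C3 (R) anti to C5 and leave the ring A acyl group on the C5 oxygen.

Step 8
Reactants: 12 (3R,5S)-7-[4-(benzyloxy)-3-methoxyphenyl]-3-hydroxyhept-1-en-5-yl 3,4-bis(benzyloxy)-5-methoxybenzoate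
Product: 13 (3R,5S)-7-[4-(benzyloxy)-3-methoxyphenyl]-3-(tert-butyldimethylsilyloxy)hept-1-en-5-yl 3,4-bis(benzyloxy)-5-methoxybenzoate
Conditions: TBSOTf, 2,6-lutidine, CH2Cl2, −78 → 0 °C
Reagents that add atoms: tert-butyldimethylsilyl trifluoromethanesulfonate, CC(C)(C)[Si](C)(C)OS(=O)(=O)C(F)(F)F
Why: Silylation of the secondary allylic alcohol with a silyl triflate and a hindered non-nucleophilic base at low temperature should outrun 1,3-acyl migration, so the ester stays on the C5 oxygen.

Step 9
Reactants: 13 (3R,5S)-7-[4-(benzyloxy)-3-methoxyphenyl]-3-(tert-butyldimethylsilyloxy)hept-1-en-5-yl 3,4-bis(benzyloxy)-5-methoxybenzoate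
Product: 15 (2S,4R)-6-[3,4-bis(benzyloxy)-5-methoxyphenyl]-2-{2-[4-(benzyloxy)-3-methoxyphenyl]ethyl}-4-(tert-butyldimethylsilyloxy)-3,4-dihydro-2H-pyran, via C2 titanium alkylidene 14 (not isolated)
Conditions: TiCl4, TMEDA, Zn dust, PbCl2 (cat.), CH3CHBr2, CH2Cl2–THF, 0 °C then 65 °C; aq. K2CO3 quench; Et3N-deactivated silica
Reagents that add atoms: none
Why: Zn (activated by catalytic PbCl2) converts CH3CHBr2 into a geminal dizinc reagent that transmetalates to the TiCl4–TMEDA complex to give a low-valent titanium ethylidene; this most plausibly first exchanges with the monosubstituted C2=CH2 alkene through a titanacyclobutane (propene is lost) to give alkylidene 14, which adds across the benzoate C1=O as an oxatitanacyclobutane and cycloreverts to the C1=C2 enol ether and a titanium oxo species, while the reverse order (ethylidenation of the ester, then enol ether–alkene metathesis) converges on the same ring. The closest known reaction type is the Takai–Utimoto alkylidenation of esters in its intramolecular form, the olefinic ester cyclisation (ring-closing carbonyl–olefin metathesis) that gives six-membered cyclic enol ethers. The one ring (O, C1, C2, C3, C4, C5) closes by attack of the alkylidene carbon C2 on the carbonyl carbon C1 with the C=O bond outside the forming ring, a 6-exo-trig [2+2] closure followed by cycloreversion. No stereocentre is created, and C3 and C5 should pass through unchanged because they are remote from the reacting atoms and the benzoate has no enolisable position. The step needs cyclisation to win over plain ester alkylidenation, which is secured by the ethylidene rather than methylidene reagent, by the presence of only one ester carbonyl and one terminal alkene, and by the anti C3/C5 arrangement that lets the silyloxy group and the ring B arm both sit pseudo-equatorial in the six-membered transition state.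

Step 10
Reactants: 15 (2S,4R)-6-[3,4-bis(benzyloxy)-5-methoxyphenyl]-2-{2-[4-(benzyloxy)-3-methoxyphenyl]ethyl}-4-(tert-butyldimethylsilyloxy)-3,4-dihydro-2H-pyran
Product: 17 5-[(2S,4R,6S)-4-(tert-butyldimethylsilyloxy)-6-[2-(4-hydroxy-3-methoxyphenyl)ethyl]tetrahydro-2H-pyran-2-yl]-3-methoxybenzene-1,2-diol, via saturated tribenzyl ether 16 (not isolated)
Conditions: H2 (1 atm), 10% Pd/C, EtOAc–EtOH, rt
Reagents that add atoms: none
Why: Heterogeneous catalytic hydrogenation, in which syn addition of hydrogen to the C1=C2 enol ether from the face opposite the C3 silyloxy group and the C5 side chain should place ring A cis to both (C1 S, all-equatorial), after which the same catalyst hydrogenolyses the three aryl benzyl ethers.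

Step 11
Reactants: 17 5-[(2S,4R,6S)-4-(tert-butyldimethylsilyloxy)-6-[2-(4-hydroxy-3-methoxyphenyl)ethyl]tetrahydro-2H-pyran-2-yl]-3-methoxybenzene-1,2-diol
Product: 18 (2S,4R,6S)-2-(3,4-dihydroxy-5-methoxyphenyl)-6-[2-(4-hydroxy-3-methoxyphenyl)ethyl]tetrahydro-2H-pyran-4-ol
Conditions: HF·pyridine, pyridine–THF, 0 °C → rt
Reagents that add atoms: none
Why: Fluoride-driven desilylation of the secondary silyl ether under buffered, non-basic conditions should spare the oxidation-prone catechol and the acid-labile benzylic C1–O bond.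

**Compound list**

1 | 4-(benzyloxy)-3-methoxybenzyl alcohol | COc1cc(CO)ccc1OCc1ccccc1 | starting material
2 | 4-(benzyloxy)-3-methoxybenzyl chloride | COc1cc(CCl)ccc1OCc1ccccc1 | intermediate
3 | methyl acetoacetate | CC(=O)CC(=O)OC | starting material
4 | methyl acetoacetate dianion (sodium lithium salt) | [Na+].[Li+].[CH2-]C(=O)[CH-]C(=O)OC | intermediate (not isolated)
5 | methyl 5-[4-(benzyloxy)-3-methoxyphenyl]-3-oxopentanoate | COc1cc(CCC(=O)CC(=O)OC)ccc1OCc1ccccc1 | intermediate
6 | methyl (3S)-5-[4-(benzyloxy)-3-methoxyphenyl]-3-hydroxypentanoate | COc1cc(CC[C@H](O)CC(=O)OC)ccc1OCc1ccccc1 | intermediate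
7 | (3S)-5-[4-(benzyloxy)-3-methoxyphenyl]-3-hydroxy-N-methoxy-N-methylpentanamide | COc1cc(CC[C@H](O)CC(=O)N(C)OC)ccc1OCc1ccccc1 | intermediate
8 | (5S)-7-[4-(benzyloxy)-3-methoxyphenyl]-5-hydroxyhept-1-en-3-one | COc1cc(CC[C@H](O)CC(=O)C=C)ccc1OCc1ccccc1 | intermediate
9 | 3,4-dihydroxy-5-methoxybenzaldehyde | O=Cc1cc(O)c(O)c(OC)c1 | starting material
10 | 3,4-bis(benzyloxy)-5-methoxybenzaldehyde | COc1cc(C=O)cc(OCc2ccccc2)c1OCc1ccccc1 | intermediate
11 | hemiacetal of 8 (C5 oxygen) with 10, bound to samarium in the flask and drawn as the free hemiacetal | COc1cc(CC[C@H](OC(O)c2cc(OCc3ccccc3)c(OCc3ccccc3)c(OC)c2)CC(=O)C=C)ccc1OCc1ccccc1 | intermediate (not isolated)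
12 | (3R,5S)-7-[4-(benzyloxy)-3-methoxyphenyl]-3-hydroxyhept-1-en-5-yl 3,4-bis(benzyloxy)-5-methoxybenzoate (anti) | COc1cc(CC[C@H](OC(=O)c2cc(OCc3ccccc3)c(OCc3ccccc3)c(OC)c2)C[C@@H](O)C=C)ccc1OCc1ccccc1 | intermediate
13 | (3R,5S)-7-[4-(benzyloxy)-3-methoxyphenyl]-3-(tert-butyldimethylsilyloxy)hept-1-en-5-yl 3,4-bis(benzyloxy)-5-methoxybenzoate (anti) | COc1cc(CC[C@H](OC(=O)c2cc(OCc3ccccc3)c(OCc3ccccc3)c(OC)c2)C[C@@H](O[Si](C)(C)C(C)(C)C)C=C)ccc1OCc1ccccc1 | intermediate
14 | titanium alkylidene at C2 of 13 (terminal CH2 replaced by titanium, ligands not shown) | COc1cc(CC[C@H](OC(=O)c2cc(OCc3ccccc3)c(OCc3ccccc3)c(OC)c2)C[C@@H](O[Si](C)(C)C(C)(C)C)C=[Ti])ccc1OCc1ccccc1 | intermediate (not isolated)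
15 | (2S,4R)-6-[3,4-bis(benzyloxy)-5-methoxyphenyl]-2-{2-[4-(benzyloxy)-3-methoxyphenyl]ethyl}-4-(tert-butyldimethylsilyloxy)-3,4-dihydro-2H-pyran (2,4-cis) | COc1cc(CC[C@H]2C[C@@H](O[Si](C)(C)C(C)(C)C)C=C(c3cc(OCc4ccccc4)c(OCc4ccccc4)c(OC)c3)O2)ccc1OCc1ccccc1 | intermediate
16 | (2S,4R,6S)-2-[3,4-bis(benzyloxy)-5-methoxyphenyl]-6-{2-[4-(benzyloxy)-3-methoxyphenyl]ethyl}-4-(tert-butyldimethylsilyloxy)tetrahydro-2H-pyran (all-cis) | COc1cc(CC[C@H]2C[C@@H](O[Si](C)(C)C(C)(C)C)C[C@@H](c3cc(OCc4ccccc4)c(OCc4ccccc4)c(OC)c3)O2)ccc1OCc1ccccc1 | intermediate (not isolated)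
17 | 5-[(2S,4R,6S)-4-(tert-butyldimethylsilyloxy)-6-[2-(4-hydroxy-3-methoxyphenyl)ethyl]tetrahydro-2H-pyran-2-yl]-3-methoxybenzene-1,2-diol | COc1cc(CC[C@H]2C[C@@H](O[Si](C)(C)C(C)(C)C)C[C@@H](c3cc(O)c(O)c(OC)c3)O2)ccc1O | intermediate
18 | (2S,4R,6S)-2-(3,4-dihydroxy-5-methoxyphenyl)-6-[2-(4-hydroxy-3-methoxyphenyl)ethyl]tetrahydro-2H-pyran-4-ol | COc1cc(CC[C@H]2C[C@@H](O)C[C@@H](c3cc(O)c(O)c(OC)c3)O2)ccc1O | target

**Step count and risks**

Total: 11 steps. Longest linear sequence: 10 steps (steps 1–5 and 7–11, from 1); step 6 prepares the ring A aldehyde in parallel.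

Steps most likely to fail:

1. Step 9 (key step). The ethylidene may only alkylidenate the ester and stop at an acyclic enol ether; the C2 titanium alkylidene may decay before it reaches the carbonyl, for example by loss of the neighbouring silyloxy group; or the enol ether may hydrolyse on work-up. The fallback sets out from 13 and comes back at 15. Methylenation of the benzoate carbonyl with Cp2TiMe2 (toluene, 70 °C, dark) should give the acyclic 1-arylvinyl ether F1. Enol ether–olefin ring-closing metathesis with second-generation Grubbs catalyst RuCl2(=CHPh)(PCy3)(H2IMes) (toluene, 70 °C, ethene purged) should then close the same C1=C2 bond and give 15.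

2. Step 7. Hemiacetal formation and hydride transfer may be slow with the electron-rich, hindered aldehyde 10, which would let oxa-Michael closure of the hydroxy enone, retro-aldol cleavage or 1,3-acyl migration compete. The fallback sets out from 8 and comes back at 13. The same samarium-catalysed reduction run with acetaldehyde, a far more reactive partner, should give the (3R,5S) C5 acetate F2. Silylation (TBSOTf, 2,6-lutidine) gives the silyl ether acetate F3, and methanolysis (K2CO3, MeOH, 0 °C) frees the C5 alcohol F4. Pinnick oxidation of 10 (NaClO2, NaH2PO4, 2-methylbut-2-ene, t-BuOH–H2O) gives 3,4-bis(benzyloxy)-5-methoxybenzoic acid F5. Steglich esterification of F4 with F5 (EDC·HCl, DMAP, CH2Cl2) returns to 13.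

3. Step 10. Facial selectivity in the hydrogen addition at C1 may be poor, or palladium may hydrogenolyse the allylic C3–O or benzylic C1–O bond. The fallback sets out from 15 and comes back at 16. Acid-catalysed addition of methanol across the enol ether (PPTS, MeOH–CH2Cl2, 0 °C) should give the C1 methyl ketal F6. Ionic reduction (Et3SiH, BF3·OEt2, CH2Cl2–MeCN, −78 to −40 °C) then delivers hydride axially to the aryl-stabilised oxocarbenium ion and should give the all-cis tetrahydropyran 16, isolated in this case. Hydrogenolysis over Pd/C under the conditions of step 10 then only has to remove the benzyl ethers on the way to 17.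

**Further compounds**

F1 | step 9 | (3R,5S)-7-[4-(benzyloxy)-3-methoxyphenyl]-5-({1-[3,4-bis(benzyloxy)-5-methoxyphenyl]ethenyl}oxy)-3-(tert-butyldimethylsilyloxy)hept-1-ene | COc1cc(CC[C@H](OC(=C)c2cc(OCc3ccccc3)c(OCc3ccccc3)c(OC)c2)C[C@@H](O[Si](C)(C)C(C)(C)C)C=C)ccc1OCc1ccccc1
F2 | step 7 | (3R,5S)-7-[4-(benzyloxy)-3-methoxyphenyl]-3-hydroxyhept-1-en-5-yl acetate | COc1cc(CC[C@H](OC(C)=O)C[C@@H](O)C=C)ccc1OCc1ccccc1
F3 | step 7 | (3R,5S)-7-[4-(benzyloxy)-3-methoxyphenyl]-3-(tert-butyldimethylsilyloxy)hept-1-en-5-yl acetate | COc1cc(CC[C@H](OC(C)=O)C[C@@H](O[Si](C)(C)C(C)(C)C)C=C)ccc1OCc1ccccc1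
F4 | step 7 | (3R,5S)-7-[4-(benzyloxy)-3-methoxyphenyl]-3-(tert-butyldimethylsilyloxy)hept-1-en-5-ol | COc1cc(CC[C@H](O)C[C@@H](O[Si](C)(C)C(C)(C)C)C=C)ccc1OCc1ccccc1
F5 | step 7 | 3,4-bis(benzyloxy)-5-methoxybenzoic acid | COc1cc(C(=O)O)cc(OCc2ccccc2)c1OCc1ccccc1
F6 | step 10 | (4R,6S)-2-[3,4-bis(benzyloxy)-5-methoxyphenyl]-6-{2-[4-(benzyloxy)-3-methoxyphenyl]ethyl}-4-(tert-butyldimethylsilyloxy)-2-methoxytetrahydro-2H-pyran (mixture at C2) | COc1cc(CC[C@H]2C[C@@H](O[Si](C)(C)C(C)(C)C)CC(OC)(c3cc(OCc4ccccc4)c(OCc4ccccc4)c(OC)c3)O2)ccc1OCc1ccccc1
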